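**Retrosynthetic overview**
- The quinone is unveiled last by para-oxidation (Teuber) of a 3-methoxy-2-methyl-5-alkenylphenol; the new carbonyl oxygen enters between OMe and the side chain.
- The aryl–C(=CH2) bond comes from a Suzuki–Miyaura coupling of a meta-borylated phenol (sterically controlled C–H borylation) with a 2-triflyloxy-1-alkene.
- The enol triflate comes from kinetic triflation of the methyl ketone (S)-3-angeloyloxy-6-methylhept-5-en-2-one.
- Key bond: the C3–O bond of the secondary angelate, made enantioselectively by a new amine-catalysed α-acyloxylation of sulcatone (its carbon chain is the whole side chain) with an angelic-acid-derived peroxide.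
- No ring is built: the only ring comes intact from the phenol and is oxidised to the quinone in the final step.

Assumption: 3-methoxy-2-methylphenol is bought (otherwise one methylation from 2-methylresorcinol), and the facial sense of the new step is assigned by analogy, the quinidine-derived pseudoenantiomer of the amine being used if it proves opposite.

**Step 1**
Reactants: 1 6-methylhept-5-en-2-one (sulcatone); 2 angelic acid, (2Z)-2-methylbut-2-enoic acid
Product: 4 (3S)-6-methyl-2-oxohept-5-en-3-yl (2Z)-2-methylbut-2-enoate, via diangeloyl peroxide 3 (not isolated)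
Conditions: 2 (2.0 equiv), DCC (2.0 equiv), 30% aq H2O2 (1.0 equiv), CH2Cl2, 0 °C, filter, wash (aq NaHCO3), dry; then 1 (3 equiv), 9-amino(9-deoxy)epi-quinine [(8S,9S)-6′-methoxycinchonan-9-amine] (10 mol %), Cl3CCO2H (20 mol %), 2,6-di-tert-butyl-4-methylphenol (10 mol %), THF, 25 °C
Reagents that add atoms: hydrogen peroxide, OO
Why: Proposed new method: the primary amine condenses with the methyl ketone to the more substituted (Z)-enamine, which attacks one peroxide oxygen of 3 in an SN2-type step while the protonated quinuclidine hydrogen-bonds the peroxide carbonyl, so the C3–O bond forms on one enamine face (S expected, to be confirmed) with angelate as leaving group and without touching the (Z)-alkene of the acyl group or the remote prenyl alkene; the closest known reaction type is the primary-amine-catalysed enantioselective α-benzoyloxylation of cyclic ketones with dibenzoyl peroxide, which has not been shown for an acyclic methyl ketone at its methylene carbon or for an unsaturated diacyl peroxide made in the flask.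

**Step 2**
Reactants: 4 (3S)-6-methyl-2-oxohept-5-en-3-yl (2Z)-2-methylbut-2-enoate
Product: 5 (3S)-6-methyl-2-[(trifluoromethanesulfonyl)oxy]hepta-1,5-dien-3-yl (2Z)-2-methylbut-2-enoate
Conditions: KN(SiMe3)2 (1.1 equiv) added to 4 and PhNTf2 (1.2 equiv), THF, −78 °C
Reagents that add atoms: N-phenylbis(trifluoromethanesulfonimide), O=S(=O)(N(c1ccccc1)S(=O)(=O)C(F)(F)F)C(F)(F)F
Why: Kinetic enolisation by the hindered amide base at the unhindered methyl group, followed by O-sulfonylation (enol triflate formation) with the trapping agent already present, leaves the tertiary C3–H and its stereocenter untouched and gives the enolate no time for acyl transfer.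

**Step 3**
Reactants: 6 3-methoxy-2-methylphenol
Product: 9 3-methoxy-2-methyl-5-(4,4,5,5-tetramethyl-1,3,2-dioxaborolan-2-yl)phenol, via aryl O-boronate 7 (not isolated), via C,O-diborylated arene 8 (not isolated)
Conditions: HBpin (3 equiv), [Ir(OMe)(cod)]2 (1.5 mol %), 4,4′-di-tert-butyl-2,2′-bipyridine (3 mol %), THF, 25 → 80 °C; then H2O
Reagents that add atoms: pinacolborane, CC1(C)OBOC1(C)C
Why: Iridium-catalysed C–H borylation is sterically controlled, so after the O–H is masked as its boronate in the flask only C5 (the one C–H not ortho to a substituent) is borylated, and aqueous work-up frees the phenol.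

**Step 4**
Reactants: 5 (3S)-6-methyl-2-[(trifluoromethanesulfonyl)oxy]hepta-1,5-dien-3-yl (2Z)-2-methylbut-2-enoate; 9 3-methoxy-2-methyl-5-(4,4,5,5-tetramethyl-1,3,2-dioxaborolan-2-yl)phenol
Product: 10 (3S)-2-(3-hydroxy-5-methoxy-4-methylphenyl)-6-methylhepta-1,5-dien-3-yl (2Z)-2-methylbut-2-enoate
Conditions: Pd(OAc)2 (3 mol %), 2-dicyclohexylphosphino-2′,6′-dimethoxybiphenyl (6 mol %), K3PO4 (3 equiv), THF/H2O (10:1), 25 °C
Reagents that add atoms: none
Why: Suzuki–Miyaura coupling: zerovalent palladium inserts into the C–OTf bond far faster than it ionises the hindered secondary allylic ester, and transmetalation and reductive elimination give the 1,1-disubstituted alkene without involving the allylic stereocenter.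

**Step 5**
Reactants: 10 (3S)-2-(3-hydroxy-5-methoxy-4-methylphenyl)-6-methylhepta-1,5-dien-3-yl (2Z)-2-methylbut-2-enoate
Product: 11 (3S)-2-(5-methoxy-4-methyl-3,6-dioxocyclohexa-1,4-dien-1-yl)-6-methylhepta-1,5-dien-3-yl (2Z)-2-methylbut-2-enoate (target)
Conditions: (KSO3)2NO (2.5 equiv), KH2PO4, acetone/H2O, 0 → 25 °C
Reagents that add atoms: potassium nitrosodisulfonate (Fremy's salt), [K+].[K+].[O]N(S(=O)(=O)[O-])S(=O)(=O)[O-]
Why: Teuber oxidation: two equivalents of the nitroxyl radical convert a phenol with a free para position into the para-quinone (the ortho position on the other side is blocked by methyl), and the alkenes, the angelate and the stereocenter are inert to this one-electron oxidant.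

**Compound list**
1 | 6-methylhept-5-en-2-one (sulcatone) | CC(=O)CCC=C(C)C | starting material
2 | angelic acid, (2Z)-2-methylbut-2-enoic acid | C/C=C(/C)C(=O)O | starting material
3 | diangeloyl peroxide, bis[(2Z)-2-methylbut-2-enoyl] peroxide | C/C=C(/C)C(=O)OOC(=O)/C(C)=C\C | intermediate
4 | (3S)-6-methyl-2-oxohept-5-en-3-yl (2Z)-2-methylbut-2-enoate | CC(=O)[C@H](CC=C(C)C)OC(=O)/C(C)=C\C | intermediate
5 | (3S)-6-methyl-2-[(trifluoromethanesulfonyl)oxy]hepta-1,5-dien-3-yl (2Z)-2-methylbut-2-enoate | C=C(OS(=O)(=O)C(F)(F)F)[C@H](CC=C(C)C)OC(=O)/C(C)=C\C | intermediate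
6 | 3-methoxy-2-methylphenol | COc1cccc(O)c1C | starting material
7 | 2-(3-methoxy-2-methylphenoxy)-4,4,5,5-tetramethyl-1,3,2-dioxaborolane | COc1cccc(OB2OC(C)(C)C(C)(C)O2)c1C | intermediate
8 | 2-[3-methoxy-2-methyl-5-(4,4,5,5-tetramethyl-1,3,2-dioxaborolan-2-yl)phenoxy]-4,4,5,5-tetramethyl-1,3,2-dioxaborolane | COc1cc(B2OC(C)(C)C(C)(C)O2)cc(OB3OC(C)(C)C(C)(C)O3)c1C | intermediate
9 | 3-methoxy-2-methyl-5-(4,4,5,5-tetramethyl-1,3,2-dioxaborolan-2-yl)phenol | COc1cc(B2OC(C)(C)C(C)(C)O2)cc(O)c1C | intermediate
10 | (3S)-2-(3-hydroxy-5-methoxy-4-methylphenyl)-6-methylhepta-1,5-dien-3-yl (2Z)-2-methylbut-2-enoate | C=C(c1cc(O)c(C)c(OC)c1)[C@H](CC=C(C)C)OC(=O)/C(C)=C\C | intermediate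
11 | (3S)-2-(5-methoxy-4-methyl-3,6-dioxocyclohexa-1,4-dien-1-yl)-6-methylhepta-1,5-dien-3-yl (2Z)-2-methylbut-2-enoate, CNP0232608.2 | C=C(C1=CC(=O)C(C)=C(OC)C1=O)[C@H](CC=C(C)C)OC(=O)/C(C)=C\C | target

**Step count**
Total: 5 steps. Longest linear sequence: 4 steps (steps 1, 2, 4 and 5 from sulcatone; step 3 is the side branch).

**Steps most likely to fail, with fallbacks**

Step 1, the new α-acyloxylation. The risks are reaction at C1 instead of C3, low enantioselectivity, oxidation of the amine by the peroxide, and loss of the (Z)-geometry. The fallback uses known chemistry only, sets out from 1 and comes back at 4. L-Proline-catalysed α-aminoxylation of 1 with nitrosobenzene (DMSO, 0 °C, ketone in excess) gives (3R)-6-methyl-3-[(phenylamino)oxy]hept-5-en-2-one F1, the (R) sense being expected by analogy with cyclohexanone. CuSO4 in MeOH at 0 °C cleaves the N–O bond to (3R)-3-hydroxy-6-methylhept-5-en-2-one F2. Mitsunobu esterification of F2 with 2 (PPh3, DIAD, THF, 0 °C) then forms the same C–O bond with inversion, with the acid acting only as a nucleophile so that its geometry is kept, and delivers 4.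

Step 2, enolate chemistry next to the ester. The risks are deprotonation at C3 with loss of ee, and acyl transfer from oxygen to the enolate carbon. The fallback puts the triflate in place before the ester; it sets out from 1 and comes back at 5. F2, made from 1 by way of F1 as above, is silylated (TBSCl, imidazole, CH2Cl2) to (3R)-3-[(tert-butyldimethylsilyl)oxy]-6-methylhept-5-en-2-one F3. Its kinetic enolate (KN(SiMe3)2, PhNTf2, THF, −78 °C) gives (3R)-3-[(tert-butyldimethylsilyl)oxy]-6-methylhepta-1,5-dien-2-yl trifluoromethanesulfonate F4. HF·pyridine frees (3R)-3-hydroxy-6-methylhepta-1,5-dien-2-yl trifluoromethanesulfonate F5, and Mitsunobu esterification with 2 (inversion) gives 5.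

Step 4, zerovalent palladium in the presence of a secondary allylic ester. Ionisation of the ester, or β-acyloxy elimination from the alkenylpalladium intermediate to an allene, may compete with the coupling. The fallback runs the cross-coupling before the ester exists; it sets out from 1 and 9 and comes back at 10. F5, from the fallback above, is coupled with 9 under the conditions of step 4 to give 5-[(3R)-3-hydroxy-6-methylhepta-1,5-dien-2-yl]-3-methoxy-2-methylphenol F6. The secondary allylic alcohol of F6 is then esterified with 2 under Mitsunobu conditions (inversion) to give 10; the carboxylic acid (pKa about 4) is engaged in preference to the phenol (pKa about 10).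

**Further compounds**
F1 | step 1 | (3R)-6-methyl-3-[(phenylamino)oxy]hept-5-en-2-one | CC(=O)[C@@H](CC=C(C)C)ONc1ccccc1
F2 | step 1 | (3R)-3-hydroxy-6-methylhept-5-en-2-one | CC(=O)[C@@H](CC=C(C)C)O
F3 | step 2 | (3R)-3-[(tert-butyldimethylsilyl)oxy]-6-methylhept-5-en-2-one | CC(=O)[C@@H](CC=C(C)C)O[Si](C)(C)C(C)(C)C
F4 | step 2 | (3R)-3-[(tert-butyldimethylsilyl)oxy]-6-methylhepta-1,5-dien-2-yl trifluoromethanesulfonate | C=C(OS(=O)(=O)C(F)(F)F)[C@@H](CC=C(C)C)O[Si](C)(C)C(C)(C)C
F5 | step 2 | (3R)-3-hydroxy-6-methylhepta-1,5-dien-2-yl trifluoromethanesulfonate | C=C(OS(=O)(=O)C(F)(F)F)[C@@H](CC=C(C)C)O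
F6 | step 4 | 5-[(3R)-3-hydroxy-6-methylhepta-1,5-dien-2-yl]-3-methoxy-2-methylphenol | C=C(c1cc(O)c(C)c(OC)c1)[C@@H](CC=C(C)C)O
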